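## Retrosynthetic overview

- Megaphone acetate ⇐ megaphone by O-acetylation. Megaphone ⇐ a 6-oxo-hexahydrobenzofuran by reductive 1,3-carbonyl transposition, which reopens the furan ring at the enol-ether C–O bond and leaves the benzylic C–O bond untouched.
- That ketone ⇐ the cross-conjugated hydrobenzofuranone by conjugate reduction of the α-methoxy enone; the methoxy-bearing centre is set under thermodynamic control.
- Hydrobenzofuranone ⇐ an oxidised 2-allyl-4,5-dimethoxyphenol (p-quinone monoketal) plus (Z)-isoelemicin by an acid-catalysed cationic [3+2] cycloaddition run under a chiral acid. This forms the C8–C1′ and C7–O bonds and all three contiguous stereocentres, including the quaternary one, in one step.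
- Ketal ⇐ 3,4-dimethoxyphenol (O-allylation, Claisen rearrangement, oxidative ketalisation); (Z)-isoelemicin ⇐ stereoretentive Suzuki coupling.
- Ring order: the six-membered ring is never built, it is the dearomatised phenol ring. The only ring closed is the tetrahydrofuran (key step), and it is reopened in the transposition.

The chiral acid in step 5 is defined as the antipode that delivers the enantiomer drawn; the first run shows which one that is.

## Route

Step 1
Reactants: 1 3,4-dimethoxyphenol; 2 allyl bromide
Product: 3 4-(allyloxy)-1,2-dimethoxybenzene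
Conditions: K2CO3, acetone, reflux
Reagents that add atoms: none
Why: Williamson ether synthesis of a phenoxide with a reactive allylic bromide; no stereocentre is formed.

Step 2
Reactants: 3 4-(allyloxy)-1,2-dimethoxybenzene
Product: 4 2-allyl-4,5-dimethoxyphenol
Conditions: N,N-diethylaniline, 195 °C
Reagents that add atoms: none
Why: Aromatic Claisen rearrangement ([3,3]-sigmatropic shift, then tautomerisation) delivers the allyl group mainly to the unhindered ortho carbon rather than the one flanked by a methoxy group; the minor regioisomer is removed by chromatography.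

Step 3
Reactants: 4 2-allyl-4,5-dimethoxyphenol
Product: 5 6-allyl-3,4,4-trimethoxycyclohexa-2,5-dien-1-one
Conditions: PhI(OAc)2, MeOH, 0 °C, NaHCO3 work-up
Reagents that add atoms: methanol, CO
Why: Hypervalent-iodine oxidative dearomatisation of a p-methoxyphenol; methanol attacks the para carbon to give the p-quinone monoketal.

Step 4
Reactants: 6 3,4,5-trimethoxyphenylboronic acid; 7 (Z)-1-bromoprop-1-ene
Product: 8 1,2,3-trimethoxy-5-[(1Z)-prop-1-en-1-yl]benzene ((Z)-isoelemicin)
Conditions: Pd(PPh3)4 (3 mol %), 2 M aq. K2CO3, 1,2-dimethoxyethane, 70 °C, sealed vessel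
Reagents that add atoms: none
Why: Suzuki–Miyaura coupling proceeds with retention of the alkenyl bromide geometry, so the Z alkene needed for the cis aryl/methyl relationship is obtained pure.

Step 5
Reactants: 5 6-allyl-3,4,4-trimethoxycyclohexa-2,5-dien-1-one; 8 (Z)-isoelemicin
Product: 11 (2R,3S,3aS)-3a-allyl-5-methoxy-3-methyl-2-(3,4,5-trimethoxyphenyl)-3,3a-dihydro-1-benzofuran-6(2H)-one, via oxocarbenium cation 9 (not isolated), via dimethyl ketal 10 (not isolated)
Conditions: 3,3'-bis(2,4,6-triisopropylphenyl)-1,1'-binaphthalene-2,2'-diyl N-(trifluoromethylsulfonyl)phosphoramidate (C51H57F3NO5PS, 10 mol %, the enantiomer that gives (2R,3S,3aS)-11), toluene, −78 to −40 °C; then 1 M aq. HCl, THF, 0 °C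
Reagents that add atoms: water, O
Why: Proposed new method: the strong chiral acid ionises ketal 5 to cation 9, held as a contact ion pair with the chiral phosphoramidate anion (counteranion-directed catalysis); the alkene carbon bearing the methyl group of 8 attacks the allyl-bearing terminus of 9 (the other terminus is deactivated by the neighbouring methoxy-bearing carbon) on the face left open by the anion, suprafacially and with the aryl group stacked over the cationic ring, so that aryl and methyl (cis, from the Z alkene) both end up anti to the allyl group while the carbonyl oxygen closes on the benzylic carbon, which sets C-2, C-3 and C-3a together; liberated methanol caps the O-methyl oxocarbenium ion as ketal 10 and returns the proton, and the acid work-up unmasks the ketone; the closest known reactions are the racemic acid-promoted formal [3+2] cycloaddition of such quinone monoketals with propenylbenzenes and chiral phosphoric acid-catalysed [3+2] couplings of quinone derivatives with styrenes.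

Step 6
Reactants: 11 (2R,3S,3aS)-hydrobenzofuranone
Product: 12 (2R,3S,3aR,5R)-3a-allyl-5-methoxy-3-methyl-2-(3,4,5-trimethoxyphenyl)-3,3a,4,5-tetrahydro-1-benzofuran-6(2H)-one
Conditions: Cu(OAc)2 (5 mol %), 1,2-bis(diphenylphosphino)benzene (5 mol %), (MeO)2MeSiH, t-BuOH, toluene, 0 °C to rt; work-up, then 1,8-diazabicyclo[5.4.0]undec-7-ene (0.2 equiv), CH2Cl2, rt
Reagents that add atoms: none
Why: Copper hydride-catalysed conjugate reduction delivers hydride to C-4 of the α-methoxy enone only (the other enone is a vinylogous ester with an oxygen-bearing β-carbon, and the isolated allyl alkene is inert); base equilibration of the ketone α-centre then places the 5-methoxy group pseudo-equatorial, trans to the pseudo-axial angular allyl group, which is the 5R configuration.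

Step 7
Reactants: 12 (2R,3S,3aR,5R)-ketone
Product: 14 megaphone, (4R,6R)-6-allyl-6-[(1S,2R)-2-hydroxy-1-methyl-2-(3,4,5-trimethoxyphenyl)ethyl]-4-methoxycyclohex-2-en-1-one, via allylic alcohol 13 (not isolated)
Conditions: i-Bu2AlH, CH2Cl2, −78 °C; then 1 M aq. HCl, THF, 0 °C
Reagents that add atoms: water, O
Why: Stork–Danheiser-type reductive 1,3-carbonyl transposition: 1,2-hydride addition to the vinylogous ester gives alcohol 13, acid ionises it to the cyclic oxocarbenium ion, water adds at C-7a and the hemiketal opens to the enone; the benzylic C–O bond is never broken, so the carbinol centre is retained, and the C-6 epimers of 13 converge.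

Step 8
Reactants: 14 megaphone
Product: 15 megaphone acetate, (4R,6R)-6-allyl-6-[(1S,2R)-2-acetoxy-1-methyl-2-(3,4,5-trimethoxyphenyl)ethyl]-4-methoxycyclohex-2-en-1-one
Conditions: Ac2O, pyridine, 4-(dimethylamino)pyridine (5 mol %), CH2Cl2, 0 °C to rt
Reagents that add atoms: acetic anhydride, CC(=O)OC(C)=O
Why: Nucleophile-catalysed O-acylation of the secondary benzylic alcohol with retention; the ketone has no enolisable α-hydrogen and no stereocentre is touched.

## Compound list

1 | 3,4-dimethoxyphenol | COc1ccc(O)cc1OC | starting material
2 | allyl bromide | C=CCBr | starting material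
3 | 4-(allyloxy)-1,2-dimethoxybenzene | C=CCOc1ccc(OC)c(OC)c1 | intermediate
4 | 2-allyl-4,5-dimethoxyphenol | C=CCc1cc(OC)c(OC)cc1O | intermediate
5 | 6-allyl-3,4,4-trimethoxycyclohexa-2,5-dien-1-one | C=CCC1=CC(OC)(OC)C(OC)=CC1=O | intermediate
6 | 3,4,5-trimethoxyphenylboronic acid | COc1cc(B(O)O)cc(OC)c1OC | starting material
7 | (Z)-1-bromoprop-1-ene | C/C=C\Br | starting material
8 | 1,2,3-trimethoxy-5-[(1Z)-prop-1-en-1-yl]benzene ((Z)-isoelemicin) | C/C=C\c1cc(OC)c(OC)c(OC)c1 | intermediate
9 | O-methyl oxocarbenium (2-allyl-4,5-dimethoxyphenoxenium) cation, ion-paired with the chiral phosphoramidate anion | C=CCC1=CC(=[O+]C)C(OC)=CC1=O | intermediate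
10 | (2R,3S,3aS)-3a-allyl-5,6,6-trimethoxy-3-methyl-2-(3,4,5-trimethoxyphenyl)-2,3,3a,6-tetrahydro-1-benzofuran | C=CC[C@]12C=C(OC)C(OC)(OC)C=C1O[C@@H](c3cc(OC)c(OC)c(OC)c3)[C@H]2C | intermediate
11 | (2R,3S,3aS)-3a-allyl-5-methoxy-3-methyl-2-(3,4,5-trimethoxyphenyl)-3,3a-dihydro-1-benzofuran-6(2H)-one | C=CC[C@]12C=C(OC)C(=O)C=C1O[C@@H](c3cc(OC)c(OC)c(OC)c3)[C@H]2C | intermediate
12 | (2R,3S,3aR,5R)-3a-allyl-5-methoxy-3-methyl-2-(3,4,5-trimethoxyphenyl)-3,3a,4,5-tetrahydro-1-benzofuran-6(2H)-one | C=CC[C@]12C[C@@H](OC)C(=O)C=C1O[C@@H](c3cc(OC)c(OC)c(OC)c3)[C@H]2C | intermediate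
13 | (2R,3S,3aR,5R)-3a-allyl-5-methoxy-3-methyl-2-(3,4,5-trimethoxyphenyl)-2,3,3a,4,5,6-hexahydro-1-benzofuran-6-ol (mixture of C-6 epimers) | C=CC[C@]12C[C@@H](OC)C(O)C=C1O[C@@H](c3cc(OC)c(OC)c(OC)c3)[C@H]2C | intermediate
14 | megaphone | C=CC[C@]1([C@H](C)[C@@H](O)c2cc(OC)c(OC)c(OC)c2)C[C@@H](OC)C=CC1=O | intermediate
15 | megaphone acetate | C=CC[C@]1([C@H](C)[C@@H](OC(C)=O)c2cc(OC)c(OC)c(OC)c2)C[C@@H](OC)C=CC1=O | target

## Step count and risks

Total steps: 8. Longest linear sequence: 7 (steps 1, 2, 3, 5, 6, 7, 8).

The three steps most likely to fail, each with a fallback: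

Step 5 is the largest risk. Asymmetric induction by ion pairing alone has no direct precedent for this cation, and three side paths are known for the racemic reaction: closure at carbon instead of oxygen ([5+2] mode), capture of the benzylic cation by the allyl group, and acid-induced Z-to-E isomerisation of 8. The fallback gives up asymmetric catalysis in favour of resolution. It sets out from 5 and 8, which are condensed with an achiral acid (CF3SO3H, 5 mol %, MeCN, −40 °C, then the same aqueous acid work-up) to give 11 as the racemate, that is 11 together with its mirror image, the (2S,3R,3aR)-hydrobenzofuranone F1. Preparative supercritical-fluid chromatography on an amylose tris(3,5-dimethylphenylcarbamate) phase removes F1, and the route is rejoined at 11.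

Step 6 can fail through 1,2-reduction of the cross-conjugated ketone or through slow hydride delivery to the neopentyl β-carbon. The fallback replaces hydride conjugate addition by heteroatom conjugate addition and radical removal. It sets out from 11: sodium phenylselenolate, made from (PhSe)2 and NaBH4 in EtOH and buffered with AcOH at 0 °C, adds to C-4 to give the 4-(phenylselanyl) ketone F2. Bu3SnH with 2,2'-azobis(2-methylpropionitrile) in benzene at 80 °C then cleaves the C–Se bond; the C-4 radical has no favourable cyclisation onto the allyl group. The same base equilibration of C-5 follows, and the route is rejoined at 12.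

Step 7 exposes the product to acid, which could ionise the electron-rich benzylic ether (epimerisation at the carbinol carbon) or remove H-5 from the allyl cation (loss of the methoxy stereocentre). The fallback moves the ionisation to basic conditions by activating the hydroxyl as a leaving group. It sets out from 12, which is reduced with i-Bu2AlH as before but worked up with aqueous potassium sodium tartrate, so that alcohol 13 is isolated. CH3SO2Cl and Et3N in CH2Cl2 at −30 °C convert it into the allylic methanesulfonate F3, which ionises spontaneously with assistance from the enol-ether oxygen. Quenching into aqueous NaHCO3/THF at 0 °C hydrolyses the oxocarbenium ion, and the route is rejoined at 14.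

## Further compounds

F1 | step 5 | (2S,3R,3aR)-3a-allyl-5-methoxy-3-methyl-2-(3,4,5-trimethoxyphenyl)-3,3a-dihydro-1-benzofuran-6(2H)-one | C=CC[C@@]12C=C(OC)C(=O)C=C1O[C@H](c3cc(OC)c(OC)c(OC)c3)[C@@H]2C
F2 | step 6 | (2R,3S,3aR)-3a-allyl-5-methoxy-3-methyl-4-(phenylselanyl)-2-(3,4,5-trimethoxyphenyl)-3,3a,4,5-tetrahydro-1-benzofuran-6(2H)-one (mixture of C-4 and C-5 epimers) | C=CC[C@]12C([Se]c4ccccc4)C(OC)C(=O)C=C1O[C@@H](c3cc(OC)c(OC)c(OC)c3)[C@H]2C
F3 | step 7 | (2R,3S,3aR,5R)-3a-allyl-5-methoxy-3-methyl-2-(3,4,5-trimethoxyphenyl)-2,3,3a,4,5,6-hexahydro-1-benzofuran-6-yl methanesulfonate (mixture of C-6 epimers) | C=CC[C@]12C[C@@H](OC)C(OS(C)(=O)=O)C=C1O[C@@H](c3cc(OC)c(OC)c(OC)c3)[C@H]2C
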